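## The problem

Compound 17 is a diaryl ether of two benzene rings. Ring A carries six different neighbours in a fixed order (C1 OH, C2 OAr, C3 Br, C4 Br, C5 Br, C6 H), and ring B is a 2,4-dibromophenyl group (C1' O, C2' Br, C4' Br). There is no stereocentre, so only position and chemoselectivity have to be controlled. The ether oxygen lies between three ortho substituents (C1–OH and C3–Br on ring A, C2'–Br on ring B), the worst case for any aryl C–O coupling. The bromine pattern of ring A runs against electrophilic substitution: the free hydroxyl directs to C4 and C6, yet C6 keeps its hydrogen, while C3 and C5, meta to the hydroxyl, are brominated. The two catechol oxygens must be told apart, with the aryl group on the oxygen next to C3–Br and the hydrogen on the oxygen next to C6–H. Five aryl C–Br bonds rule out zerovalent palladium, hot copper catalysis, alkyllithiums and dissolving metals once the rings are in place, and C3'–H between two bromines is acidic enough for lithium dialkylamides to start halogen migration. The feature that opens another way is that C3, C4, C5 and C6 of ring A carry Br, Br, Br and H, exactly the carbon periphery of 2,3,4-tribromothiophene 3, while C1 and C2 are adjacent, both bound to oxygen, and C2–OAr is at the oxidation level of an ynol ether carbon. Ring A can therefore be read as thiophene 3 in which sulfur has been replaced by a two-carbon ArO–C≡C–[O] unit.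

## Retrosynthesis

**17 ⇒ 15.** The C1–O bond is exchanged for C1–B. A triple bond cannot carry an aryloxy group and a hydroxyl equivalent at once in an isolable compound, whereas boron on an sp carbon is ordinary. Hydrogen at C1 would leave a C–H hydroxylation with no handle. Boronate 15 is no smaller than 17, but C1 becomes a carbon that an alkyne can supply. The forward step (through borate 16) must be an ipso oxidation that is faster than protodeboronation and leaves five C–Br bonds alone.

**15 ⇒ 5 + 13.** The ring A bonds C2–C3 and C1–C6 are cut, and a sulfonyl bridge is restored between C3 and C6 (adduct 14).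
- Any other pair of ring bonds would need a brominated acetylene as the two-carbon piece, or a diene that bears oxygen and bromine side by side.
- Only this cut puts Br, Br, Br, H into one piece (5) and both heteroatom-bearing carbons into the other (13).
- A hexa-differentiated benzene falls into a five-membered heterocycle and a linear alkyne, and the crowded ether bond is no longer made at an arene carbon at all.
- The forward reaction must deliver one orientation (boron-bearing carbon to C5–H of 5) and must outrun the self-dimerisation of 5.

**13 ⇒ 9.** The C(sp)–B bond is cut and HBr is added back across the triple bond (through 12, 11 and 10). The alternative of attaching the aryloxy group to a finished alkynylboron compound has no dependable polarity. Compound 9 is a stable bromoalkene. The base must eliminate and metalate without touching the ring B bromines or C3'–H.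

**9 ⇒ 7.** The vinylic C–Br bond is cut (through dibromide 8). This only raises the oxidation level of the two-carbon unit. It asks for bromine addition to the enol ether in preference to substitution on ring B, which the two deactivating bromines secure.

**7 ⇒ 6.** The O–C(vinyl) bond is cut. This is the only bond made to the ether oxygen in the whole route, and it goes to an unhindered CH of a vinyl donor rather than to a di-ortho-substituted arene carbon. The precursor is commercial phenol 6.

**5 ⇒ 3.** The two S–O bonds are cut (through sulfoxide 4). Oxidation switches the aromatic, unreactive thiophene into an electron-poor diene with a built-in leaving bridge. It needs an oxidant strong enough for a sulfur that three bromines have depleted.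

**3 ⇒ 1.** C5–H is exchanged for C5–Br (through 2). The two α positions of commercial 1 are equivalent and exchange faster than the β positions, so a single bromine can be removed without a regiochemical question.

## Roads not taken

**Alternative 1:** This is the obvious cut, the ether bond between two finished rings.
- Forward: 4,5,6-tribromo-2-methoxyphenol A1, whose free oxygen is the one next to bromine, is O-arylated with a 2,4-dibromophenyl electrophile (Ullmann coupling or a diaryliodonium salt). This gives 1,2,3-tribromo-4-(2,4-dibromophenoxy)-5-methoxybenzene A2, which is demethylated.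
- The line is short, and A1 is one bromination away from a commercial phenol.
- It makes the most hindered bond of the molecule by direct attack on that hindrance.
- Copper cannot be expected to distinguish the intended halide from the bromines present.
- The iodonium variant discards one brominated aryl group per coupling.
- A methyl group is carried only to tell the oxygens apart.
- The chosen plan needs no protecting group and no arene C–O coupling. Alternative 1 is kept as the safety net.

**Alternative 2:** The C2–O bond is cut with ring A as the electrophile.
- Forward: SNAr of 6 on 3,4,5-tribromo-2-fluorobenzaldehyde A3 gives 3,4,5-tribromo-2-(2,4-dibromophenoxy)benzaldehyde A4, and a Dakin oxidation gives 17.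
- A3 still holds the whole ring A problem, five contiguous substituents in an order that no directing effect builds.
- Its formyl group activates C4–Br (para) as well as C2–F.
- The cut moves the difficulty into the starting material instead of removing it.

**Alternative 3:** The same two ring bonds (C2–C3, C1–C6) are cut, but the two-carbon piece is at the acid oxidation level.
- Forward: 2-(2,4-dibromophenoxy)-1,1-bis(trimethylsilyloxy)ethene A5, two steps from 6, is combined with 5. Loss of the sulfonyl bridge and of one silyloxy group would give a phenol directly, without boron and one step shorter.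
- In a ketene acetal the nucleophilic carbon is the one that bears OAr. It should lead bond formation to the unhindered C5–H of 5, which places OAr next to hydrogen.
- The product would then be the isomer 2,3,4-tribromo-6-(2,4-dibromophenoxy)phenol A6.
- In 13 the nucleophilic carbon is the one that becomes C1, so the innate polarity works for the target instead of against it.

Key step: step 6

Remark on the chemistry: 9 is expected as a Z/E mixture and is drawn as the Z isomer. Both isomers lead to the same alkyne 10, so the geometry has no bearing on the route. Compounds 4, 8 and 14 are racemic transients, and 17 has no stereocentre.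

## Route

**Step 1**
Reactants: 1 tetrabromothiophene
Product: 3 2,3,4-tribromothiophene, via 3,4,5-tribromo-2-thienyllithium 2 (not isolated)
Conditions: n-BuLi (1.0 equiv), Et2O, −78 °C; then MeOH, −78 °C → rt
Reagents that add atoms: none
Why: Bromine–lithium exchange on the perbromothiophene goes to an α position, where sulfur and the flanking bromine stabilise the carbanion. The two α positions of 1 are equivalent, so one equivalent of n-BuLi should give the single thienyllithium 2, and protonation at −78 °C forestalls halogen migration.

**Step 2**
Reactants: 3 2,3,4-tribromothiophene
Product: 5 2,3,4-tribromothiophene 1,1-dioxide, via 2,3,4-tribromothiophene 1-oxide 4 (not isolated)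
Conditions: H2O2·urea, (CF3CO)2O, MeCN, 0 °C → rt
Reagents that add atoms: urea–hydrogen peroxide, OO.NC(N)=O (both sulfone oxygens, passed on through CF3CO3H made in the flask)
Why: Peracid oxidation of polyhalothiophenes to their 1,1-dioxides is a known reaction type, and CF3CO3H is electrophilic enough for the depleted sulfur. Excess oxidant should carry 4 on to 5 before 4 can cycloadd, and the three bromines slow self-dimerisation, so 5 should be isolable if kept cold and used soon.

**Step 3**
Reactants: 6 2,4-dibromophenol
Product: 7 2,4-dibromo-1-(vinyloxy)benzene
Conditions: vinyl acetate (2 equiv), [Ir(cod)Cl]2 (1 mol %), Na2CO3, toluene, 100 °C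
Reagents that add atoms: vinyl acetate, C=COC(C)=O
Why: This is an iridium-catalysed transfer vinylation of a phenol by a vinyl ester, run under weakly basic conditions that should not insert into aryl bromides. The O–C bond is made to an unhindered sp2 CH, so the ortho bromine of 6 costs little.

**Step 4**
Reactants: 7 2,4-dibromo-1-(vinyloxy)benzene
Product: 9 (Z)-2,4-dibromo-1-(2-bromovinyloxy)benzene, via 2,4-dibromo-1-(1,2-dibromoethoxy)benzene 8 (not isolated)
Conditions: Br2 (1.0 equiv), CH2Cl2, −78 °C; then iPr2NEt (1.5 equiv), −78 °C → reflux
Reagents that add atoms: bromine, BrBr
Why: This is the bromination–dehydrobromination of a vinyl ether. Bromine adds to the electron-rich double bond far faster than it substitutes the deactivated ring B, and the hindered amine removes HBr from 8 with loss of the oxygen-activated α-bromide. Neither the geometry nor the regiochemistry of this elimination matters, since every bromovinyl isomer gives 10 in step 5.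

**Step 5**
Reactants: 9 (Z)-2,4-dibromo-1-(2-bromovinyloxy)benzene
Product: 13 2-[(2,4-dibromophenoxy)ethynyl]-4,4,5,5-tetramethyl-1,3,2-dioxaborolane, via 2,4-dibromo-1-(ethynyloxy)benzene 10 (not isolated), via lithium (2,4-dibromophenoxy)acetylide 11 (not isolated), via lithium alkynyl(isopropoxy)pinacolborate 12 (not isolated)
Conditions: LiN(SiMe3)2 (2.3 equiv), THF, −78 → 0 °C; iPrOBpin, −78 °C; HCl·Et2O (1.0 equiv), −78 °C → rt; filtration under Ar
Reagents that add atoms: 2-isopropoxy-4,4,5,5-tetramethyl-1,3,2-dioxaborolane, CC(C)OB1OC(C)(C)C(C)(C)O1
Why: Anti E2 loss of HBr from (Z)-9 gives 10, which the second equivalent of amide deprotonates at once, so the polymerisable terminal ynol ether never builds up. Trapping an alkynyllithium with an alkoxy pinacol borate and opening the ate complex with anhydrous HCl is the standard alkynylboronate synthesis. LiN(SiMe3)2 is chosen because it neither exchanges aryl bromides nor is basic enough to metalate C3'–H.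

**Step 6**
Reactants: 5 2,3,4-tribromothiophene 1,1-dioxide; 13 2-[(2,4-dibromophenoxy)ethynyl]-4,4,5,5-tetramethyl-1,3,2-dioxaborolane
Product: 15 2-[3,4,5-tribromo-2-(2,4-dibromophenoxy)phenyl]-4,4,5,5-tetramethyl-1,3,2-dioxaborolane, via 7-thianorbornadiene 7,7-dioxide adduct 14 (not isolated)
Conditions: toluene, 90 °C, Ar sweep; 5 (1.5 equiv) added in portions
Reagents that add atoms: none
Why: Proposed new method: a boryl-substituted aryl ynol ether has not been shown as the 2π partner of a thiophene 1,1-dioxide; the closest known reaction types are the inverse-electron-demand Diels–Alder reaction/SO2 extrusion of tetrahalothiophene 1,1-dioxides with alkynes (giving tetrahalobenzenes) and the cycloaddition/CO2 extrusion of alkynylboronates with 2-pyrones (giving arylboronates). Mechanism: the low-lying LUMO of 5 and the oxygen-raised HOMO of 13 combine in a concerted, asynchronous [4+2] addition across C2 and C5 of 5 to give 14, whose sulfonyl bridge leaves by an irreversible cheletropic retro-addition driven by aromatisation. Ring A is closed in the intermolecular [4+2] mode by the two new bonds C1–C6 and C2–C3, and all six substituents are in place the moment it forms. The two bridgehead stereocentres of 14 vanish with SO2, so no stereocontrol is required. The selectivity needed is orientation: the aryloxy lone pair pushes and the boron p orbital pulls in the same sense, so the boron-bearing alkyne carbon is the nucleophilic terminus and should lead bond formation to C5–H of 5, the unhindered diene terminus, attack at which places the developing negative charge on brominated C4 and on C2, which is brominated and α to sulfur. The oxygen-stabilised alkyne carbon then closes on C2–Br, which puts OAr next to Br and boron next to H, and sterics (Bpin beside H rather than Br) point the same way. An aryl ynol ether has no β-hydrogen for retro-ene ketene formation, so 13 should stand the heating, and with no metal, base or nucleophile present the five C–Br bonds are spectators. Portionwise addition of 5 keeps its concentration low and disfavours its self-dimerisation.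

**Step 7**
Reactants: 15 2-[3,4,5-tribromo-2-(2,4-dibromophenoxy)phenyl]-4,4,5,5-tetramethyl-1,3,2-dioxaborolane
Product: 17 3,4,5-tribromo-2-(2,4-dibromophenoxy)phenol, via aryl pinacol borate 16 (not isolated)
Conditions: 30 % aq H2O2, NaOH (1.1 equiv), THF, 0 °C; then 1 M HCl
Reagents that add atoms: hydrogen peroxide, OO
Why: This is the standard ipso oxidation of an arylboronate. Hydroperoxide adds to boron, a 1,2-aryl shift gives 16, and hydrolysis gives the phenol with oxygen exactly where boron stood (C1). For a boronate with one ortho substituent the oxidation should be much faster than protodeboronation, and no C–Br bond is touched.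

## Compound list

1 | tetrabromothiophene | Brc1sc(Br)c(Br)c1Br | starting material
2 | 3,4,5-tribromo-2-thienyllithium | [Li]c1sc(Br)c(Br)c1Br | intermediate
3 | 2,3,4-tribromothiophene | Brc1csc(Br)c1Br | intermediate
4 | 2,3,4-tribromothiophene 1-oxide (racemic at sulfur) | O=S1C=C(Br)C(Br)=C1Br | intermediate
5 | 2,3,4-tribromothiophene 1,1-dioxide | O=S1(=O)C=C(Br)C(Br)=C1Br | intermediate
6 | 2,4-dibromophenol | Oc1ccc(Br)cc1Br | starting material
7 | 2,4-dibromo-1-(vinyloxy)benzene | C=COc1ccc(Br)cc1Br | intermediate
8 | 2,4-dibromo-1-(1,2-dibromoethoxy)benzene (racemic) | BrCC(Br)Oc1ccc(Br)cc1Br | intermediate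
9 | (Z)-2,4-dibromo-1-(2-bromovinyloxy)benzene | Br/C=C\Oc1ccc(Br)cc1Br | intermediate
10 | 2,4-dibromo-1-(ethynyloxy)benzene | C#COc1ccc(Br)cc1Br | intermediate
11 | lithium (2,4-dibromophenoxy)acetylide | [Li]C#COc1ccc(Br)cc1Br | intermediate
12 | lithium [(2,4-dibromophenoxy)ethynyl](isopropoxy)pinacolborate | [Li+].CC(C)O[B-]1(C#COc2ccc(Br)cc2Br)OC(C)(C)C(C)(C)O1 | intermediate
13 | 2-[(2,4-dibromophenoxy)ethynyl]-4,4,5,5-tetramethyl-1,3,2-dioxaborolane | CC1(C)OB(C#COc2ccc(Br)cc2Br)OC1(C)C | intermediate
14 | 1,5,6-tribromo-2-(2,4-dibromophenoxy)-3-(pinacolboryl)-7-thiabicyclo[2.2.1]hepta-2,5-diene 7,7-dioxide (racemic) | O=S1(=O)C2(Br)C(Br)=C(Br)C1C(B3OC(C)(C)C(C)(C)O3)=C2Oc4ccc(Br)cc4Br | intermediate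
15 | 2-[3,4,5-tribromo-2-(2,4-dibromophenoxy)phenyl]-4,4,5,5-tetramethyl-1,3,2-dioxaborolane | CC1(C)OB(OC1(C)C)c2cc(Br)c(Br)c(Br)c2Oc3ccc(Br)cc3Br | intermediate
16 | 2-[3,4,5-tribromo-2-(2,4-dibromophenoxy)phenoxy]-4,4,5,5-tetramethyl-1,3,2-dioxaborolane | CC1(C)OB(OC1(C)C)Oc2cc(Br)c(Br)c(Br)c2Oc3ccc(Br)cc3Br | intermediate
17 | 3,4,5-tribromo-2-(2,4-dibromophenoxy)phenol | Oc1cc(Br)c(Br)c(Br)c1Oc1ccc(Br)cc1Br | target

## Step count and least certain steps

Total steps: 7. Longest linear sequence: 5 (steps 3, 4, 5, 6 and 7 from 6). The branch from 1 to 5 has 2 steps.

**Step 6 (key step, proposed new method).**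
- The vacant boron orbital and the weakly donating dibromophenoxy group may lower the alkyne HOMO so far that cycloaddition becomes slower than the self-dimerisation of 5 and the thermal decay of 13.
- Bond formation may turn stepwise, by conjugate attack at C4 of the vinyl sulfone, and end in a [2+2] closure or in loss of orientation.
- Fallback, known chemistry only: the ring synthesis is given up and the ether bond is made on a finished ring A.
  - Guaiacol is tribrominated (Br2, AcOH) ortho and para to its free hydroxyl and para to its methoxy group. This gives 4,5,6-tribromo-2-methoxyphenol F1, whose free oxygen is the one next to bromine.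
  - 1,3-Dibromobenzene is converted with I2, mCPBA and TfOH into bis(2,4-dibromophenyl)iodonium triflate F2.
  - Metal-free O-arylation of the potassium salt of F1 with F2 proceeds by ligand coupling at trivalent iodine, which tolerates ortho substituents and aryl bromides. It gives 1,2,3-tribromo-4-(2,4-dibromophenoxy)-5-methoxybenzene F3.
  - Demethylation of F3 with BBr3 gives 17.
  - This line draws on no intermediate of the route. It sets out from commercial materials in place of 1 and 6 and comes back to the route at 17.

**Step 5.**
- Elimination with the silylamide may be incomplete. A stronger amide would invite metalation of ring B at C3'–H followed by halogen migration.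
- The push–pull alkyne may suffer hydration and protodeboronation while it is released from 12 and isolated.
- Fallback: this sets out from 11 and comes back at 15, with borylation moved from the alkyne to the arene.
  - 11 is quenched with Me3SiCl to [(2,4-dibromophenoxy)ethynyl]trimethylsilane F4, a neutral silyl ynol ether that should stand chromatography and storage.
  - Cycloaddition of F4 with 5 under the conditions of step 6 gives [3,4,5-tribromo-2-(2,4-dibromophenoxy)phenyl]trimethylsilane F5. Silicon polarises the alkyne in the same sense as boron and withdraws no π density.
  - Ipso-borodesilylation with BBr3 gives dibromo[3,4,5-tribromo-2-(2,4-dibromophenoxy)phenyl]borane F6, which is esterified with pinacol to 15.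

**Step 2.**
- Oxidation may stall at the sulfoxide stage, with Diels–Alder dimerisation of the S-oxide.
- The dioxide may dimerise through its less substituted C4=C5 edge.
- The free α position may be hydroxylated.
- Fallback: this sets out from 2 and comes back at 5.
  - 2 is quenched with Me3SiCl instead of MeOH to give (3,4,5-tribromothiophen-2-yl)trimethylsilane F7. Its silyl group enriches the sulfur and blocks the free α position.
  - Peracid oxidation gives 2,3,4-tribromo-5-(trimethylsilyl)thiophene 1,1-dioxide F8, which should be storable.
  - Protodesilylation of the α-sulfonyl C–Si bond (Bu4NF, AcOH, low temperature) sets 5 free just before step 6.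

**Step 3.**
- Vinyl transfer to a hindered, rather acidic phenol may be slow, and unreacted phenol may add to the product under acid catalysis.
- Fallback: this sets out from 6 and comes back at 7. Williamson alkylation of 6 with excess 1,2-dibromoethane (K2CO3, MeCN) gives 2,4-dibromo-1-(2-bromoethoxy)benzene F9, and E2 elimination with KOtBu in THF gives 7.

## Further compounds

F1 | step 6 | 4,5,6-tribromo-2-methoxyphenol | COc1cc(Br)c(Br)c(Br)c1O
F2 | step 6 | bis(2,4-dibromophenyl)iodonium triflate | Brc1ccc([I+]c2ccc(Br)cc2Br)c(Br)c1.[O-]S(=O)(=O)C(F)(F)F
F3 | step 6 | 1,2,3-tribromo-4-(2,4-dibromophenoxy)-5-methoxybenzene | COc1cc(Br)c(Br)c(Br)c1Oc1ccc(Br)cc1Br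
F4 | step 5 | [(2,4-dibromophenoxy)ethynyl]trimethylsilane | C[Si](C)(C)C#COc1ccc(Br)cc1Br
F5 | step 5 | [3,4,5-tribromo-2-(2,4-dibromophenoxy)phenyl]trimethylsilane | C[Si](C)(C)c1cc(Br)c(Br)c(Br)c1Oc1ccc(Br)cc1Br
F6 | step 5 | dibromo[3,4,5-tribromo-2-(2,4-dibromophenoxy)phenyl]borane | BrB(Br)c1cc(Br)c(Br)c(Br)c1Oc1ccc(Br)cc1Br
F7 | step 2 | (3,4,5-tribromothiophen-2-yl)trimethylsilane | C[Si](C)(C)c1sc(Br)c(Br)c1Br
F8 | step 2 | 2,3,4-tribromo-5-(trimethylsilyl)thiophene 1,1-dioxide | C[Si](C)(C)C1=C(Br)C(Br)=C(Br)S1(=O)=O
F9 | step 3 | 2,4-dibromo-1-(2-bromoethoxy)benzene | BrCCOc1ccc(Br)cc1Br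
A1 | alternative 1 | 4,5,6-tribromo-2-methoxyphenol | COc1cc(Br)c(Br)c(Br)c1O
A2 | alternative 1 | 1,2,3-tribromo-4-(2,4-dibromophenoxy)-5-methoxybenzene | COc1cc(Br)c(Br)c(Br)c1Oc1ccc(Br)cc1Br
A3 | alternative 2 | 3,4,5-tribromo-2-fluorobenzaldehyde | O=Cc1cc(Br)c(Br)c(Br)c1F
A4 | alternative 2 | 3,4,5-tribromo-2-(2,4-dibromophenoxy)benzaldehyde | O=Cc1cc(Br)c(Br)c(Br)c1Oc1ccc(Br)cc1Br
A5 | alternative 3 | 2-(2,4-dibromophenoxy)-1,1-bis(trimethylsilyloxy)ethene | C[Si](C)(C)OC(O[Si](C)(C)C)=COc1ccc(Br)cc1Br
A6 | alternative 3 | 2,3,4-tribromo-6-(2,4-dibromophenoxy)phenol | Oc1c(Br)c(Br)c(Br)cc1Oc1ccc(Br)cc1Br
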